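The constants used here were set for the occasion; no experiment stands behind them.

Take 0.386 M: this is S*, the crossover level, the amount of solid substrate at which self-condensation consumes it as fast as it can dissolve into an empty solution.

solid substrate 1.1 M; solid reagent 0.990 M; time 4.0 d

    dissolved substrate + coupling partner → target (k1 = 0.41 /M/h)
    solid substrate ⇌ dissolved substrate, rate k2*(cs2 - [dissolved substrate]) while solid is left; crystals form when [dissolved substrate] > cs2 (cs2 = 0.42 M, k2 = 0.085 /h)
    2 solid substrate → self-condensation product (k3 = 0.12 /M/h)
    2 dissolved substrate → side product (k4 = 0.73 /M/h)
    solid reagent ⇌ coupling partner, rate k5*(cs5 - [coupling partner]) while solid is left; crystals form when [coupling partner] > cs5 (cs5 = 0.098 M, k5 = 0.42 /h)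

* target at 4.0 d, in percent of the solid substrate charged
* the change that raises the amount of target at 4.0 d, in percent of the solid substrate charged most ("none" if none brings more than 2 percentage points) (red / grey / ochre / teal / none)
* amount of target at 4.0 d, in percent of the solid substrate charged, after teal

- red: doubling the solubility in step 5, all else as stated
- grey: doubling the solubility in step 2, all else as stated
- ochre: doubling the dissolution coefficient of step 5, all else as stated
- teal: doubling the dissolution coefficient of step 2, all else as stated

- percent here means solid substrate units held: one side product or self-condensation product counts as two
- two of one species on the left: rate k times its square, two consumed each time
- solid substrate, solid reagent is a solid; its amount is given per volume of the solution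
- at the start none of the solid substrate is in solution
- at the start none of the solid reagent is in solution
- run time (flask): 4.0 d

At the start of the flask, self-condensation takes 0.290 M/h, far more than the 0.0357 M/h that dissolution gives at most. The first falls with the square of the solid and the second does not, so you may say roughly that solid above S* self-condenses and solid below it dissolves. Target is then the dissolved share, S* over the charge, times the part of dissolved substrate that couples.

Which numbers must you know well? Take the coupling partner at its solubility and balance dissolution against both losses of dissolved substrate: I reckon 0.119 M dissolved while solid lasts. The dissolution coefficient of the solid reagent should matter little: at 0.42 /h it refills the coupling partner faster than the 0.0489 /h at which coupling drains it. The solubility of the coupling partner should matter nearly in proportion: coupling, at 0.0402 /h, takes dissolved substrate more slowly than dimerisation to side product, at 0.174 /h, so the share that couples follows that solubility. The solubility and dissolution coefficient of the substrate pull two ways: they raise S*, but they raise the dissolved level too.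

Now the numbers. Of the 0.119 M dissolved, 18.7% couples. That gives me 6.57%, then 11.7% after red and 7.25% after teal, so I pick red.

The forecast also picks red, but its yields are higher than mine: 9.2%, and 9.6% after teal. It reasons that “The coupling partner stays close to its solubility”.

The simulation gives 9.02%, best red with a gain of 5.7 percentage points, and 8.95% after teal.

In this flask, S* reckons 64.9% of the charge for self-condensation product, and 60.1% stands there at 4.00 d. For the neighbour flask with 0.66 M of solid substrate, the same S* gives 41.5%, and that flask holds 42.6% self-condensation product with 13.5% target.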